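## Retrosynthetic overview

- Feature: the 4‑pyranone ring O1–C2(OMe)–C3(Et)–C4(=O)–C5(Et)–C6(chain) consists of two butanoate units, C2–C3 with its ethyl group and C4–C5 with its ethyl group, joined through O1 and through the C3–C4 bond.
- The acetate, the silyl ether and the O‑methyl group at C2 are removed last, which leads back to a 3,5‑diethyl‑4‑hydroxy‑2‑pyranone that carries the silylated side chain.
- The only ring is opened at C3–C4: intramolecular Claisen (Dieckmann) closure of a (Z)‑enol butanoate, in which O1–C2 and O1–C6 already exist.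
- The enol butanoate comes from O‑butanoylation of a β‑keto ester, itself made by crossed Claisen condensation of methyl butanoate with the imidazolide of a C12 acid.
- The C12 acid and the single stereocentre come from (S)‑propylene oxide and non‑8‑enylmagnesium bromide, then silylation, hydroboration and oxidation.

Key step: step 7

Remark: the β‑keto ester of step 5 is carried forward as a mixture of C2 epimers, because C2 becomes trigonal in step 6.

## Route

Step 1
Reactants: 1 9‑bromonon‑1‑ene; 2 (S)‑propylene oxide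
Product: 4 (S)‑dodec‑11‑en‑2‑ol, via non‑8‑enylmagnesium bromide 3 (not isolated)
Conditions: Mg, THF, rt to 40 °C; then CuI (10 mol %), 2, −30 → 0 °C; aq NH4Cl
Reagents that add atoms: none
Why: Copper‑catalysed Grignard opening of a terminal epoxide proceeds by SN2 attack at the unsubstituted CH2, so the C–O stereocentre of (S)‑propylene oxide is carried over untouched and becomes the (S)‑carbinol of 4.

Step 2
Reactants: 4 (S)‑dodec‑11‑en‑2‑ol
Product: 5 (S)‑tert‑butyl(dodec‑11‑en‑2‑yloxy)dimethylsilane
Conditions: TBSCl, imidazole, DMF, rt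
Reagents that add atoms: tert‑butyldimethylsilyl chloride (TBSCl), CC(C)(C)[Si](C)(C)Cl
Why: Silyl ether formation with TBSCl and imidazole masks the carbinol against the bases and acylating agents that follow and does not touch the stereocentre.

Step 3
Reactants: 5 (S)‑tert‑butyl(dodec‑11‑en‑2‑yloxy)dimethylsilane
Product: 7 (S)‑11‑(tert‑butyldimethylsilyloxy)dodecan‑1‑ol, via B‑alkyl‑9‑BBN adduct 6 (not isolated)
Conditions: 9‑BBN, THF, 0 °C → rt; then NaOH, 30% H2O2, 0 °C → rt
Reagents that add atoms: hydrogen peroxide, OO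
Why: Hydroboration–oxidation with the bulky 9‑BBN places boron on the terminal carbon of the monosubstituted alkene, and alkaline peroxide converts the C–B bond into the primary alcohol.

Step 4
Reactants: 7 (S)‑11‑(tert‑butyldimethylsilyloxy)dodecan‑1‑ol
Product: 8 (S)‑11‑(tert‑butyldimethylsilyloxy)dodecanoic acid
Conditions: TEMPO (20 mol %), PhI(OAc)2 (2.2 equiv), MeCN/H2O 1:1, rt
Reagents that add atoms: water, O
Why: TEMPO/PhI(OAc)2 oxidation in aqueous acetonitrile takes a primary alcohol through the aldehyde hydrate to the carboxylic acid under conditions that a secondary silyl ether should withstand.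

Step 5
Reactants: 8 (S)‑11‑(tert‑butyldimethylsilyloxy)dodecanoic acid; 9 methyl butanoate
Product: 12 methyl (13S)‑13‑(tert‑butyldimethylsilyloxy)‑2‑ethyl‑3‑oxotetradecanoate, via acyl imidazolide 10 (not isolated), via lithium enolate of methyl butanoate 11 (not isolated)
Conditions: 8, CDI, THF, rt; 9 (2.3 equiv), LiN(iPr)2 (2.2 equiv), THF, −78 °C; add 10, −78 °C; AcOH quench
Reagents that add atoms: none
Why: Crossed Claisen condensation in which the acyl imidazolide acylates the preformed lithium enolate of methyl butanoate at carbon, while a second equivalent of enolate deprotonates the keto ester as it forms and so prevents double acylation; the new centre C2 arises as a mixture of epimers, which is of no account.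

Step 6
Reactants: 12 methyl (13S)‑13‑(tert‑butyldimethylsilyloxy)‑2‑ethyl‑3‑oxotetradecanoate; 13 butanoyl chloride
Product: 15 methyl (2Z,13S)‑3‑(butanoyloxy)‑13‑(tert‑butyldimethylsilyloxy)‑2‑ethyltetradec‑2‑enoate, via sodium enolate 14 (not isolated)
Conditions: NaH (1.05 equiv), THF, 0 °C; then 13 (1.1 equiv), −78 → 0 °C
Reagents that add atoms: none
Why: O‑Acylation of a β‑keto ester enolate, in which the sodium enolate in THF is a U‑shaped chelate with the enolate oxygen cis to the ester and carbon C2 is fully substituted, so the hard acid chloride should be taken up at oxygen with the (Z) geometry fixed by the chelate, as in the formation of (Z)‑enol phosphates and enol triflates from sodium enolates of β‑keto esters.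

Step 7
Reactants: 15 methyl (2Z,13S)‑3‑(butanoyloxy)‑13‑(tert‑butyldimethylsilyloxy)‑2‑ethyltetradec‑2‑enoate
Product: 17 (S)‑6‑[10‑(tert‑butyldimethylsilyloxy)undecyl]‑3,5‑diethyl‑4‑hydroxy‑2H‑pyran‑2‑one, via lithium pyranolate 16 (not isolated)
Conditions: 15 added to LiN(SiMe3)2 (3.0 equiv), THF, −78 °C, then → 0 °C; cold 0.5 M HCl to pH 3
Reagents that add atoms: none
Why: Proposed new method: LiN(SiMe3)2 removes a proton from the butanoyl CH2 (the only ester α‑CH in 15, since C5 is fully substituted), and the ester enolate carbon C3 adds to the cis‑disposed methyl ester carbon C4 and expels methoxide, which forms the C3–C4 bond; the closest known reaction type is the Dieckmann‑type intramolecular Claisen closure of methyl O‑acylsalicylates to 4‑hydroxycoumarins and of β‑acyloxy esters to 4‑hydroxy‑5,6‑dihydro‑2‑pyranones, carried over here to an acyclic tetrasubstituted enol ester. The pyranone ring closes in a 6‑(enolendo)‑exo‑trig mode, with O1–C2 and O1–C6 already in place. No stereocentre is formed, and the silyl‑protected carbinol is remote and untouched. The step needs cyclisation to outrun E1cB loss of ethylketene and acyl transfer to liberated methoxide; the (Z) geometry keeps C3 within reach of C4, inverse addition into excess base turns every molecule into its enolate before methoxide is set free, and immediate deprotonation of the product to the delocalised 4‑oxido‑2‑pyranone anion 16 makes ring closure irreversible. Should the enolate fragment, O‑acylation of the chelated keto ester enolate by the ketene would return the same enolate, so this path can still feed the cyclisation.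

Step 8
Reactants: 17 (S)‑6‑[10‑(tert‑butyldimethylsilyloxy)undecyl]‑3,5‑diethyl‑4‑hydroxy‑2H‑pyran‑2‑one
Product: 19 (S)‑6‑[10‑(tert‑butyldimethylsilyloxy)undecyl]‑3,5‑diethyl‑2‑methoxy‑4H‑pyran‑4‑one, via hydroxypyrylium triflate 18 (not isolated)
Conditions: MeOTf (1.5 equiv), CH2Cl2, 0 °C → rt; aq NaHCO3
Reagents that add atoms: methyl trifluoromethanesulfonate (MeOTf), COS(=O)(=O)C(F)(F)F
Why: Base‑free O‑methylation with a hard methylating agent, in which the neutral 4‑hydroxy‑2‑pyranone should react at its most basic site, the C2 carbonyl oxygen, to give the 4‑hydroxy‑2‑methoxypyrylium salt 18, which loses the OH proton on bicarbonate work‑up and leaves the 2‑methoxy‑4‑pyranone, the established regiochemical outcome for 3,5‑dialkyl‑4‑hydroxy‑2‑pyranones, while the acid equivalent stays bound in the pyrylium salt and should spare the silyl ether.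

Step 9
Reactants: 19 (S)‑6‑[10‑(tert‑butyldimethylsilyloxy)undecyl]‑3,5‑diethyl‑2‑methoxy‑4H‑pyran‑4‑one
Product: 20 (S)‑3,5‑diethyl‑6‑(10‑hydroxyundecyl)‑2‑methoxy‑4H‑pyran‑4‑one
Conditions: HF·pyridine, pyridine, THF, 0 °C → rt
Reagents that add atoms: none
Why: Fluoride‑mediated desilylation with pyridine‑buffered HF·pyridine cleaves only the Si–O bond, so the carbinol keeps its (S) configuration and the methoxypyranone should not be hydrolysed.

Step 10
Reactants: 20 (S)‑3,5‑diethyl‑6‑(10‑hydroxyundecyl)‑2‑methoxy‑4H‑pyran‑4‑one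
Product: 21 (S)‑11‑(3,5‑diethyl‑6‑methoxy‑4‑oxo‑4H‑pyran‑2‑yl)undecan‑2‑yl acetate (CNP0203650.1)
Conditions: Ac2O, pyridine, DMAP (cat.), CH2Cl2, rt
Reagents that add atoms: acetic anhydride, CC(=O)OC(C)=O
Why: DMAP‑catalysed acetylation of the secondary alcohol with acetic anhydride forms the ester at oxygen without breaking the C–O bond of the stereocentre, so the (S) configuration is retained.

## Compound list

1 | 9‑bromonon‑1‑ene | C=CCCCCCCCBr | starting material
2 | (S)‑propylene oxide, (S)‑2‑methyloxirane | C[C@H]1CO1 | starting material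
3 | non‑8‑en‑1‑ylmagnesium bromide (formed in the flask) | C=CCCCCCCC[Mg]Br | intermediate
4 | (S)‑dodec‑11‑en‑2‑ol | C=CCCCCCCCC[C@H](C)O | intermediate
5 | (S)‑tert‑butyl(dodec‑11‑en‑2‑yloxy)dimethylsilane | C=CCCCCCCCC[C@H](C)O[Si](C)(C)C(C)(C)C | intermediate
6 | (S)‑9‑[11‑(tert‑butyldimethylsilyloxy)dodecyl]‑9‑borabicyclo[3.3.1]nonane (formed in the flask) | C1CCC2CCCC1B2CCCCCCCCCC[C@H](C)O[Si](C)(C)C(C)(C)C | intermediate
7 | (S)‑11‑(tert‑butyldimethylsilyloxy)dodecan‑1‑ol | OCCCCCCCCCC[C@H](C)O[Si](C)(C)C(C)(C)C | intermediate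
8 | (S)‑11‑(tert‑butyldimethylsilyloxy)dodecanoic acid | OC(=O)CCCCCCCCC[C@H](C)O[Si](C)(C)C(C)(C)C | intermediate
9 | methyl butanoate | CCCC(=O)OC | starting material
10 | (S)‑11‑(tert‑butyldimethylsilyloxy)‑1‑(1H‑imidazol‑1‑yl)dodecan‑1‑one (formed in the flask) | O=C(CCCCCCCCC[C@H](C)O[Si](C)(C)C(C)(C)C)n1ccnc1 | intermediate
11 | lithium 1‑methoxybut‑1‑en‑1‑olate, lithium enolate of methyl butanoate (formed in the flask) | CCC=C(OC)O[Li] | intermediate
12 | methyl (13S)‑13‑(tert‑butyldimethylsilyloxy)‑2‑ethyl‑3‑oxotetradecanoate (mixture of C2 epimers) | CCC(C(=O)OC)C(=O)CCCCCCCCC[C@H](C)O[Si](C)(C)C(C)(C)C | intermediate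
13 | butanoyl chloride | CCCC(=O)Cl | starting material
14 | sodium (2Z,13S)‑13‑(tert‑butyldimethylsilyloxy)‑2‑ethyl‑1‑methoxy‑1‑oxotetradec‑2‑en‑3‑olate, chelated enolate of 12 (formed in the flask) | [Na+].[O-]/C(CCCCCCCCC[C@H](C)O[Si](C)(C)C(C)(C)C)=C(/CC)C(=O)OC | intermediate
15 | methyl (2Z,13S)‑3‑(butanoyloxy)‑13‑(tert‑butyldimethylsilyloxy)‑2‑ethyltetradec‑2‑enoate | CCCC(=O)O/C(CCCCCCCCC[C@H](C)O[Si](C)(C)C(C)(C)C)=C(/CC)C(=O)OC | intermediate
16 | lithium (S)‑6‑[10‑(tert‑butyldimethylsilyloxy)undecyl]‑3,5‑diethyl‑2‑oxo‑2H‑pyran‑4‑olate (formed in the flask) | [Li+].CCc1c([O-])c(CC)c(CCCCCCCCC[C@H](C)O[Si](C)(C)C(C)(C)C)oc1=O | intermediate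
17 | (S)‑6‑[10‑(tert‑butyldimethylsilyloxy)undecyl]‑3,5‑diethyl‑4‑hydroxy‑2H‑pyran‑2‑one | CCc1c(O)c(CC)c(CCCCCCCCC[C@H](C)O[Si](C)(C)C(C)(C)C)oc1=O | intermediate
18 | (S)‑2‑[10‑(tert‑butyldimethylsilyloxy)undecyl]‑3,5‑diethyl‑4‑hydroxy‑6‑methoxypyrylium trifluoromethanesulfonate (formed in the flask) | CCc1c(O)c(CC)c(OC)[o+]c1CCCCCCCCC[C@H](C)O[Si](C)(C)C(C)(C)C.[O-]S(=O)(=O)C(F)(F)F | intermediate
19 | (S)‑6‑[10‑(tert‑butyldimethylsilyloxy)undecyl]‑3,5‑diethyl‑2‑methoxy‑4H‑pyran‑4‑one | CCc1c(CCCCCCCCC[C@H](C)O[Si](C)(C)C(C)(C)C)oc(OC)c(CC)c1=O | intermediate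
20 | (S)‑3,5‑diethyl‑6‑(10‑hydroxyundecyl)‑2‑methoxy‑4H‑pyran‑4‑one | CCc1c(CCCCCCCCC[C@H](C)O)oc(OC)c(CC)c1=O | intermediate
21 | (S)‑11‑(3,5‑diethyl‑6‑methoxy‑4‑oxo‑4H‑pyran‑2‑yl)undecan‑2‑yl acetate, CNP0203650.1 | CCc1c(CCCCCCCCC[C@H](C)OC(C)=O)oc(OC)c(CC)c1=O | target

## Step count and risk

Total step count: 10 steps.
Longest linear sequence: 10 steps (1 → 21).

Steps most likely to fail:

1. Step 7 (bears the label "Proposed new method:"). The ester enolate may lose ethylketene by E1cB, after which the ketene may recombine with the keto ester enolate at carbon instead of oxygen. Unreacted enol ester may be cleaved by the methoxide that is set free. The base may also deprotonate the allylic CH2 of the chain at C6 instead of the butanoyl CH2.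
Fallback (known chemistry): it sets out from acid 8 through its imidazolide 10 and comes back at 17. Methyl 2‑ethyl‑3‑oxohexanoate F1, made by Claisen self‑condensation of methyl butanoate 9 with NaOMe, is deprotonated twice (NaH, then n‑BuLi, THF, 0 °C) and acylated at C4 by 10 at −78 °C. This should give the 3,5‑diketo ester methyl (15S)‑15‑(tert‑butyldimethylsilyloxy)‑2,4‑diethyl‑3,5‑dioxohexadecanoate F2. DBU in toluene at reflux then closes the O1–C2 lactone bond by enol attack on the methyl ester with loss of methanol and should give 17. Both operations, γ‑acylation of a β‑keto ester dianion and base‑mediated lactonisation of a 3,5‑dioxo ester to a 4‑hydroxy‑2‑pyranone, are established reaction types.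

2. Step 6. The ambident enolate may be acylated at carbon C2, or the chelate may open so that the enolate is acylated in an extended form and the (Z) geometry is lost.
Fallback: it sets out from 12 and comes back at 15, and it separates the choice of oxygen from the choice of geometry. 12 is acylated with 13 under non‑chelating amine conditions (Et3N, DMAP cat., CH2Cl2, 0 °C). These should acylate oxygen cleanly but give largely methyl (2E,13S)‑3‑(butanoyloxy)‑13‑(tert‑butyldimethylsilyloxy)‑2‑ethyltetradec‑2‑enoate F3. F3 would then be isomerised by triplet‑sensitised irradiation (xanthone or acetophenone, 350 nm, MeCN). 15 is separated by chromatography and recovered F3 is irradiated again.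

3. Step 8. The strong acid held in the pyrylium salt may cleave the silyl ether, and the freed carbinol oxygen may then be methylated by MeOTf.
Fallback: it sets out from 17 and comes back at 21, and it changes the order so that no acid‑labile group is present during methylation. HF·pyridine in THF/pyridine should give (S)‑3,5‑diethyl‑4‑hydroxy‑6‑(10‑hydroxyundecyl)‑2H‑pyran‑2‑one F4. Ac2O, pyridine and DMAP would acetylate both oxygens to (S)‑11‑(4‑acetoxy‑3,5‑diethyl‑2‑oxo‑2H‑pyran‑6‑yl)undecan‑2‑yl acetate F5. Brief methanolysis (NaHCO3, MeOH, 0 °C) should remove only the pyranyl acetate, a vinylogous mixed anhydride, and leave (S)‑11‑(3,5‑diethyl‑4‑hydroxy‑2‑oxo‑2H‑pyran‑6‑yl)undecan‑2‑yl acetate F6. MeOTf in CH2Cl2 followed by aqueous NaHCO3 would then give 21 directly, and steps 9 and 10 fall away.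

Further compounds
F1 | step 7 | methyl 2‑ethyl‑3‑oxohexanoate | CCCC(=O)C(CC)C(=O)OC
F2 | step 7 | methyl (15S)‑15‑(tert‑butyldimethylsilyloxy)‑2,4‑diethyl‑3,5‑dioxohexadecanoate | CCC(C(=O)OC)C(=O)C(CC)C(=O)CCCCCCCCC[C@H](C)O[Si](C)(C)C(C)(C)C
F3 | step 6 | methyl (2E,13S)‑3‑(butanoyloxy)‑13‑(tert‑butyldimethylsilyloxy)‑2‑ethyltetradec‑2‑enoate | CCCC(=O)O/C(CCCCCCCCC[C@H](C)O[Si](C)(C)C(C)(C)C)=C(\CC)C(=O)OC
F4 | step 8 | (S)‑3,5‑diethyl‑4‑hydroxy‑6‑(10‑hydroxyundecyl)‑2H‑pyran‑2‑one | CCc1c(O)c(CC)c(CCCCCCCCC[C@H](C)O)oc1=O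
F5 | step 8 | (S)‑11‑(4‑acetoxy‑3,5‑diethyl‑2‑oxo‑2H‑pyran‑6‑yl)undecan‑2‑yl acetate | CCc1c(OC(C)=O)c(CC)c(CCCCCCCCC[C@H](C)OC(C)=O)oc1=O
F6 | step 8 | (S)‑11‑(3,5‑diethyl‑4‑hydroxy‑2‑oxo‑2H‑pyran‑6‑yl)undecan‑2‑yl acetate | CCc1c(O)c(CC)c(CCCCCCCCC[C@H](C)OC(C)=O)oc1=O
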